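The cyclohexane C5–C10 is read as the contraction product of a lactone-fused cycloheptene. Quaternary C10 (methyl, vinyl) beside the C9 acetate is a masked β-acyloxy aldehyde with an α-quaternary carbon. In the key step the C1–C10 epoxide of the seven-membered ring (C1, C5–C10) opens at C10 under Lewis acid. The C1–C5 ring bond shifts to C10, and C1 is expelled as the formyl group. One operation shrinks the ring by one carbon and fixes C10 stereospecifically, with five stereocentres, both esters and the α-methylene lactone already in place. The precursor, an epoxy acetate, comes from allylboration, Nozaki–Hiyama–Kishi addition and ring-closing metathesis.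

Key step: step 16

Remark on numbering: elemane numbering throughout. Ring C5–C10; C1=C2 vinyl and C14 methyl on C10; C4(=C3)–C15 on C5; lactone C7–C11(=C13)–C12(=O)–O–C8. α is the face of O8 and O9, β is the face of C14.
Assumption: (R)-5-(hydroxymethyl)furan-2(5H)-one (1) is taken as a catalogue compound, like its (S)-antipode.

Step 1
Reactants: 1 (R)-5-(hydroxymethyl)furan-2(5H)-one
Product: 2 (R)-5-[(tert-butyldiphenylsilyloxy)methyl]furan-2(5H)-one
Conditions: TBDPSCl, imidazole, DMF, 0 °C to rt
Reagents that add atoms: tert-butyl(chloro)diphenylsilane, CC(C)(C)[Si](Cl)(c1ccccc1)c1ccccc1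
Why: Standard silylation of the primary alcohol puts an acid-stable, bulky group on C9, leaves the C8 stereocentre untouched and will shield one face of the butenolide.

Step 2
Reactants: 2 (R)-5-[(tert-butyldiphenylsilyloxy)methyl]furan-2(5H)-one
Product: 3 (4R,5R)-5-[(tert-butyldiphenylsilyloxy)methyl]-4-(1,3-dioxolan-2-yl)dihydrofuran-2(3H)-one (C6 acetal on C7 trans to C9 on C8)
Conditions: 1,3-dioxolane (solvent), Ph2CO (10 mol %), hν (350 nm), rt
Reagents that add atoms: 1,3-dioxolane, C1COCO1
Why: In this photosensitised Giese-type radical conjugate addition the nucleophilic 1,3-dioxolan-2-yl radical (masked formyl carbon C6) should add to the β-carbon C7 anti to the silyloxymethyl group, which sets C7 trans to C8.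

Step 3
Reactants: 3 dioxolanyl lactone
Product: 4 (2R,3R)-2-[(tert-butyldiphenylsilyloxy)methyl]-5-oxotetrahydrofuran-3-carbaldehyde (C6 aldehyde, 7,8-trans)
Conditions: 2 M aq HCl, THF, 40 °C
Reagents that add atoms: water, O
Why: Acid hydrolysis of the cyclic acetal frees the C6 aldehyde while the TBDPS ether and the lactone survive, and the trans arrangement at C7 is also the thermodynamically preferred one.

Step 4
Reactants: 5 2-methylbut-1-en-3-yne
Product: 6 4,4,5,5-tetramethyl-2-[(1E)-3-methylbuta-1,3-dien-1-yl]-1,3,2-dioxaborolane
Conditions: HBpin, Cp2ZrHCl (5 mol %), Et3N (5 mol %), neat, 60 °C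
Reagents that add atoms: pinacolborane, [H]B1OC(C)(C)C(C)(C)O1
Why: Zirconium-catalysed hydroboration adds H–B syn and anti-Markovnikov to the terminal alkyne only, which should give the (E)-dienylboronate and leave the 1,1-disubstituted alkene alone.

Step 5
Reactants: 6 (E)-dienylboronate
Product: 8 4,4,5,5-tetramethyl-2-[(2E)-4-methylpenta-2,4-dien-1-yl]-1,3,2-dioxaborolane, via lithium chloromethyl boronate complex 7 (not isolated)
Conditions: BrCH2Cl, n-BuLi, THF, −78 °C to rt
Reagents that add atoms: bromochloromethane, ClCBr; n-butyllithium, [Li]CCCC (lithium counter-ion of 7 only)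
Why: In this Matteson homologation chloromethyllithium made in situ adds to boron and the dienyl group undergoes a 1,2-metallate shift with loss of chloride, which inserts one CH2 and keeps the E geometry.

Step 6
Reactants: 4 C6 aldehyde; 8 (E)-allylic boronate
Product: 10 homoallylic alcohol (7,8-trans lactone with the chain C6H(OH)–C5H(vinyl)(isopropenyl) on C7; OH anti to isopropenyl in the zigzag C7–C6–C5–C1; 6S,5R), via pinacol borate ester 9 (not isolated)
Conditions: (S)-TRIP (5 mol %), 4 Å MS, toluene, −30 °C; aqueous work-up
Reagents that add atoms: none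
Why: This chiral-phosphoric-acid-catalysed allylboration runs through a chair Zimmerman–Traxler transition state, so attack through the γ-carbon makes the C5–C6 bond with vinyl (C1) and isopropenyl on C5, the E-boronate fixes the 5,6-anti relationship, and the (S)-catalyst should steer addition to the Si face of the weakly biased aldehyde to set C6.

Step 7
Reactants: 10 homoallylic alcohol
Product: 12 Mannich base (CH2NMe2 on C11, trans to the C7 side chain), via dilithio alkoxide enolate 11 (not isolated)
Conditions: LDA (2.3 equiv), THF, −78 °C; CH2=NMe2+ I−, −78 to −20 °C; H2O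
Reagents that add atoms: N,N-dimethylmethyleneiminium iodide (Eschenmoser's salt), C=[N+](C)C.[I-]; lithium diisopropylamide, [Li]N(C(C)C)C(C)C (lithium of 11 only)
Why: Mannich-type α-aminomethylation of the lactone enolate (the hydroxyl rides as its alkoxide and the enolised lactone cannot translactonise) should occur anti to the C7 side chain and stores the future exocyclic methylene C13 in a form that is blind to metathesis.

Step 8
Reactants: 12 Mannich base
Product: 13 C6 angelate of 12
Conditions: angelic acid, 2,4,6-trichlorobenzoyl chloride, Et3N, toluene, rt; then 12, 80 °C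
Reagents that add atoms: angelic acid, C/C=C(/C)C(=O)O
Why: Yamaguchi-type mixed-anhydride esterification without a nucleophilic catalyst acylates the hindered C6 alcohol with retention at C6 and is the established way to avoid Z-to-E isomerisation of angelates.

Step 9
Reactants: 13 angelate silyl ether
Product: 14 primary C9 alcohol
Conditions: HF·pyridine, THF/pyridine, 0 °C to rt
Reagents that add atoms: none
Why: Fluoride-mediated desilylation in an acidic buffer frees the primary C9 alcohol without acyl migration, ester cleavage or loss of dimethylamine.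

Step 10
Reactants: 14 primary alcohol
Product: 15 C9 aldehyde
Conditions: Dess–Martin periodinane, CH2Cl2, 0 °C to rt
Reagents that add atoms: none
Why: Dess–Martin oxidation stops at the aldehyde under near-neutral conditions (the amine is masked by the acetic acid that forms), so the C8 stereocentre next to the new formyl group should not epimerise.

Step 11
Reactants: 15 C9 aldehyde
Product: 16 allylic alcohol C9H(OH)–C10(CH3)=CH2 (O9 anti to O8 in the zigzag C7–C8–C9–C10)
Conditions: 2-bromopropene, CrCl2 (4 equiv), NiCl2 (1 mol %), DMF, rt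
Reagents that add atoms: 2-bromopropene, C=C(C)Br
Why: In this Nozaki–Hiyama–Kishi coupling the isopropenylchromium(III) reagent adds only to the aldehyde, tolerates lactone, angelate, amine and alkenes, and under polar Felkin–Anh control (attack anti to the C8–O bond, no chelation by the acyloxy oxygen) should give the 8,9-anti alcohol that sets C9.

Step 12
Reactants: 16 triene alcohol
Product: 17 lactone-fused cyclohept-1(10)-en-9α-ol (ring C1, C5–C10; isopropenyl on C5, angelate on C6, Mannich base intact)
Conditions: Grubbs II (5 mol %), TsOH·H2O (1.05 equiv), CH2Cl2 (2 mM), 40 °C; aq NaHCO3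
Reagents that add atoms: none
Why: In this ring-closing metathesis the catalyst should load on the monosubstituted C5 vinyl group and close onto the hydroxyl-activated 1,1-disubstituted alkene to the trisubstituted cycloheptene, while the C5 isopropenyl group has no productive ring size, the angelate is inert, and the protonated Mannich base removes both amine poisoning and the five-membered closure that an exocyclic methylene would allow.

Step 13
Reactants: 17 cycloheptenol Mannich base
Product: 19 α-methylene-γ-butyrolactone cycloheptenol, via trimethylammonium iodide 18 (not isolated)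
Conditions: MeI, THF, rt; then aq NaHCO3, rt
Reagents that add atoms: iodomethane, CI (its methyl group enters 18 only)
Why: Quaternisation followed by mild-base E1cB (Hofmann-type) elimination of trimethylamine unveils the α-methylene lactone under conditions that spare the angelate and the allylic alcohol.

Step 14
Reactants: 19 cycloheptenol
Product: 20 1α,10α-epoxy-9α-alcohol
Conditions: VO(acac)2 (5 mol %), t-BuOOH (decane), CH2Cl2, 0 °C
Reagents that add atoms: tert-butyl hydroperoxide, CC(C)(C)OO
Why: Hydroxyl-directed vanadium-catalysed epoxidation delivers oxygen syn to the C9 α-hydroxyl group, which sets C1 and C10 as the α-epoxide, and touches neither the remote isopropenyl group nor the electron-poor alkenes.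

Step 15
Reactants: 20 epoxy alcohol
Product: 21 epoxy acetate
Conditions: Ac2O, Et3N, DMAP (cat.), CH2Cl2, 0 °C to rt
Reagents that add atoms: acetic anhydride, CC(=O)OC(C)=O
Why: DMAP-catalysed acetylation installs the final C9 acetate with retention and makes C9 electron-poor, which blocks any semipinacol shift from that carbon in the next step.

Step 16
Reactants: 21 epoxy acetate
Product: 22 ring-contracted aldehyde (cyclohexane C5–C10; C10 carries β-CH3 and α-CHO)
Conditions: BF3·OEt2 (0.3 equiv), CH2Cl2, −78 to −40 °C
Reagents that add atoms: none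
Why: BF3 binds the epoxide oxygen, the tertiary C10–O bond ionises and, in concert, the C1–C5 σ-bond lying anti to it migrates to C10 while C1 collapses to the aldehyde (Meinwald rearrangement with ring contraction, seven to six). The closest known reaction type is the Lewis-acid rearrangement of 1-methylcycloalkene oxides and of cyclic 2,3-epoxy acylates to ring-contracted aldehydes with an α-quaternary carbon. The ring C5–C10 is closed by this suprafacial 1,2-alkyl shift and not by a cyclisation, so no tether or ring-closure mode is involved. C10 is the only new stereocentre: C5 attacks it from the β face opposite the departing α-oxygen set in step 14, which leaves methyl β and formyl α, and the migrating C5 keeps its configuration. The step needs the C5 shift to beat the C1 hydride shift, proton loss and any migration from C9; the branched, allylic C5 is the best migrating group, the electron-poor acetate at C9 (cis to the leaving oxygen) can neither push nor participate, and low temperature curbs elimination. The trans-lactone stays diequatorial, and the esters and electron-poor alkenes should be inert to substoichiometric BF3 at low temperature.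

Step 17
Reactants: 22 aldehyde
Product: 23 15-deoxo compound (vinyl on C10, isopropenyl on C5)
Conditions: Tebbe reagent (1.1 equiv), pyridine (cat.), THF/toluene, −40 to 0 °C; aq NaOH
Reagents that add atoms: Tebbe reagent, C[Al-]1(C)C[Ti](C2C=CC=C2)(C2C=CC=C2)[Cl+]1
Why: Tebbe methylenation is non-basic and much faster with the aldehyde than with ester or lactone carbonyl groups at low temperature, so the C1 formyl group should become the vinyl group without Michael addition to the α-methylene lactone.

Step 18
Reactants: 23 15-deoxo compound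
Product: 24 CNP0228039.1 (target)
Conditions: SeO2 (1.5 equiv), 1,4-dioxane, 70 °C
Reagents that add atoms: selenium dioxide, O=[Se]=O
Why: Riley allylic oxidation (ene reaction, then [2,3]-shift) should pick the isopropenyl group, the only electron-rich alkene with accessible allylic C–H bonds (the vinyl group has none, the acrylate-type alkenes are deactivated, C5–H is buried between C6 and quaternary C10), and carry its methyl group C15 to the enal.

Compound list
1 | (R)-5-(hydroxymethyl)furan-2(5H)-one | OC[C@@H]1OC(=O)C=C1 | starting material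
2 | (R)-5-[(tert-butyldiphenylsilyloxy)methyl]furan-2(5H)-one | CC(C)(C)[Si](c1ccccc1)(c1ccccc1)OC[C@@H]1OC(=O)C=C1 | intermediate
3 | (4R,5R)-dioxolanyl lactone | CC(C)(C)[Si](c1ccccc1)(c1ccccc1)OC[C@@H]1OC(=O)C[C@H]1C1OCCO1 | intermediate
4 | (2R,3R)-lactone C6 aldehyde | CC(C)(C)[Si](c1ccccc1)(c1ccccc1)OC[C@@H]1OC(=O)C[C@H]1C=O | intermediate
5 | 2-methylbut-1-en-3-yne | C=C(C)C#C | starting material
6 | (E)-dienyl pinacol boronate | CC(=C)/C=C/B1OC(C)(C)C(C)(C)O1 | intermediate
7 | lithium chloromethyl boronate complex | [Li+].CC(=C)/C=C/[B-]1(CCl)OC(C)(C)C(C)(C)O1 | intermediate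
8 | (E)-4-methylpenta-2,4-dienyl pinacol boronate | CC(=C)/C=C/CB1OC(C)(C)C(C)(C)O1 | intermediate
9 | pinacol borate ester of 10 | CC(C)(C)[Si](c1ccccc1)(c1ccccc1)OC[C@@H]1OC(=O)C[C@H]1[C@@H](OB1OC(C)(C)C(C)(C)O1)[C@H](C=C)C(C)=C | intermediate
10 | homoallylic alcohol | CC(C)(C)[Si](c1ccccc1)(c1ccccc1)OC[C@@H]1OC(=O)C[C@H]1[C@@H](O)[C@H](C=C)C(C)=C | intermediate
11 | dilithio alkoxide enolate | [Li+].[Li+].CC(C)(C)[Si](c1ccccc1)(c1ccccc1)OC[C@@H]1OC([O-])=C[C@H]1[C@@H]([O-])[C@H](C=C)C(C)=C | intermediate
12 | Mannich base | CC(C)(C)[Si](c1ccccc1)(c1ccccc1)OC[C@@H]1OC(=O)[C@H](CN(C)C)[C@H]1[C@@H](O)[C@H](C=C)C(C)=C | intermediate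
13 | C6 angelate | CC(C)(C)[Si](c1ccccc1)(c1ccccc1)OC[C@@H]1OC(=O)[C@H](CN(C)C)[C@H]1[C@@H](OC(=O)/C(C)=C\C)[C@H](C=C)C(C)=C | intermediate
14 | primary C9 alcohol | OC[C@@H]1OC(=O)[C@H](CN(C)C)[C@H]1[C@@H](OC(=O)/C(C)=C\C)[C@H](C=C)C(C)=C | intermediate
15 | C9 aldehyde | O=C[C@@H]1OC(=O)[C@H](CN(C)C)[C@H]1[C@@H](OC(=O)/C(C)=C\C)[C@H](C=C)C(C)=C | intermediate
16 | C9 allylic alcohol | C=C(C)[C@H](O)[C@@H]1OC(=O)[C@H](CN(C)C)[C@H]1[C@@H](OC(=O)/C(C)=C\C)[C@H](C=C)C(C)=C | intermediate
17 | cycloheptenol Mannich base | C1=C(C)[C@H](O)[C@@H]2OC(=O)[C@H](CN(C)C)[C@H]2[C@@H](OC(=O)/C(C)=C\C)[C@H]1C(C)=C | intermediate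
18 | trimethylammonium iodide | [I-].C1=C(C)[C@H](O)[C@@H]2OC(=O)[C@H](C[N+](C)(C)C)[C@H]2[C@@H](OC(=O)/C(C)=C\C)[C@H]1C(C)=C | intermediate
19 | α-methylene lactone cycloheptenol | C1=C(C)[C@H](O)[C@@H]2OC(=O)C(=C)[C@H]2[C@@H](OC(=O)/C(C)=C\C)[C@H]1C(C)=C | intermediate
20 | 1α,10α-epoxy-9α-alcohol | C[C@@]13[C@H](O)[C@@H]2OC(=O)C(=C)[C@H]2[C@@H](OC(=O)/C(C)=C\C)[C@@H](C(C)=C)[C@@H]1O3 | intermediate
21 | epoxy acetate | C[C@@]13[C@H](OC(C)=O)[C@@H]2OC(=O)C(=C)[C@H]2[C@@H](OC(=O)/C(C)=C\C)[C@@H](C(C)=C)[C@@H]1O3 | intermediate
22 | ring-contracted aldehyde | O=C[C@]1(C)[C@H](OC(C)=O)[C@@H]2OC(=O)C(=C)[C@H]2[C@@H](OC(=O)/C(C)=C\C)[C@H]1C(C)=C | intermediate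
23 | 15-deoxo compound | C=C[C@]1(C)[C@H](OC(C)=O)[C@@H]2OC(=O)C(=C)[C@H]2[C@@H](OC(=O)/C(C)=C\C)[C@H]1C(C)=C | intermediate
24 | CNP0228039.1 | C=C[C@]1(C)[C@H](OC(C)=O)[C@@H]2OC(=O)C(=C)[C@H]2[C@@H](OC(=O)/C(C)=C\C)[C@H]1C(=C)C=O | target

Total step count: 18. Longest linear sequence: 16 steps (steps 1–3 and 6–18).

Steps most likely to fail

1. Step 16. A hydride shift from C1 or proton loss from the developing C10 cation may outrun the shift of the C1–C5 ring bond, so the ring does not contract. The fallback sets out from 19 and comes back at 22.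
   - A rhenium(VII)-catalysed suprafacial 1,3-transposition (Ph3SiOReO3, Et2O, 0 °C) moves the hydroxyl group from C9 to C1. It gives the transposed allylic alcohol F1 (C9=C10 alkene, 1α-OH); its equilibrium partner 19 is recycled.
   - VO(acac)2/t-BuOOH then gives the 9α,10α-epoxy 1α-alcohol F2.
   - SnCl4 (CH2Cl2, −78 °C) triggers a type-III semipinacol rearrangement. The carbinol carbon C1 hands its C1–C5 ring bond to C10, again seven- to six-membered, now driven by carbonyl formation at the carbinol carbon. This leads to the β-hydroxy aldehyde F3, whose C9 oxygen stems from the epoxide.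
   - Acetylation (Ac2O, DMAP) gives 22.

2. Step 11. Facial selectivity in the addition to the α-acyloxy aldehyde may be poor, so C9 forms as an epimer mixture. The fallback sets out from 16 (as that mixture) and comes back at 16. Dess–Martin oxidation gives the isopropenyl ketone F4. An oxazaborolidine-catalysed (CBS) borane reduction, with the catalyst antipode matched to the 9α-alcohol and excess borane to saturate the amine, then sets C9 by hydride delivery instead of carbon addition.

3. Step 18. Oxidation may stall at the allylic alcohol, run on past the aldehyde, or stray to the angelate methyl groups on prolonged heating. The fallback sets out from 23 and comes back at 24. Ene-type allylic chlorination of the electron-rich isopropenyl group (Ca(OCl)2, solid CO2, CH2Cl2/H2O, 0 °C) gives the allylic chloride F5. Kornblum oxidation (DMSO, NaHCO3, NaI cat., 40 °C) converts it into the enal.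

Further compounds
F1 | step 16 | transposed allylic alcohol (C9=C10, 1α-OH) | CC1=C[C@@H]2OC(=O)C(=C)[C@H]2[C@@H](OC(=O)/C(C)=C\C)[C@@H](C(C)=C)[C@@H]1O
F2 | step 16 | 9α,10α-epoxy 1α-alcohol | C[C@]12O[C@@H]2[C@@H]3OC(=O)C(=C)[C@H]3[C@@H](OC(=O)/C(C)=C\C)[C@@H](C(C)=C)[C@@H]1O
F3 | step 16 | β-hydroxy aldehyde (9α-OH) | O=C[C@]1(C)[C@H](O)[C@@H]2OC(=O)C(=C)[C@H]2[C@@H](OC(=O)/C(C)=C\C)[C@H]1C(C)=C
F4 | step 11 | isopropenyl ketone | C=C(C)C(=O)[C@@H]1OC(=O)[C@H](CN(C)C)[C@H]1[C@@H](OC(=O)/C(C)=C\C)[C@H](C=C)C(C)=C
F5 | step 18 | allylic chloride (C15–Cl) | C=C[C@]1(C)[C@H](OC(C)=O)[C@@H]2OC(=O)C(=C)[C@H]2[C@@H](OC(=O)/C(C)=C\C)[C@H]1C(=C)CCl
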